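## Retrosynthetic overview

1. Target 21 ⇐ nonamethyl ether 20 by global O‑demethylation.
2. Second dihydrofuran ring (C8c–C7c and C7c–O bonds) ⇐ [4+1] annulation of o‑quinone methide 18 (from sulfone 15) with chiral 2,4‑dimethoxybenzyl sulfonium ylide 19.
3. Seven‑membered ring (C7b–ring B bond) ⇐ acid‑induced Friedel–Crafts closure of stilbene 12; sulfone 15 ⇐ phenol 14 + 3,5‑dimethoxybenzaldehyde + sulfinate.
4. First dihydrofuran ring ⇐ [4+1] annulation of o‑quinone methide 10 (dearomatised sulfone 6) with chiral 4‑methoxybenzyl sulfonium ylide 11; 6 ⇐ one‑sided condensation on the symmetric resorcinol‑stilbene 4.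
5. 4 ⇐ Horner–Wadsworth–Emmons olefination. Ring order: first dihydrofuran → cycloheptane → second dihydrofuran.

**Assumptions.** Both enantiomers of isothiocineole are bought (each is otherwise one step from limonene). The one that delivers the (2R,3R)‑dihydrobenzofuran is used in step 4 and its enantiomer, for the (2S,3S) series, in step 8; the first run settles the choice.

**Labels.** C7a/C8a = O‑bearing and aryl‑bearing carbons of the first dihydrofuran; C7b/C8b = CH(aryl) and CH2 of the seven‑membered ring; C7c/C8c = the same two carbons of the second dihydrofuran. Ring A = 4‑oxyphenyl on C7a; ring B = 3,5‑dioxyphenyl on C8a; ring C = 2,4‑dioxyphenyl on C7b; ring D = central ring; ring E = 2,4‑dioxyphenyl on C7c; ring F = 3,5‑dioxyphenyl on C8c. The target is (7aR,8aR,7bR,7cS,8cS).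

## Route

Step 1
Reactants: 1 2,4‑dimethoxybenzyl alcohol
Product: 2 diethyl (2,4‑dimethoxybenzyl)phosphonate
Conditions: P(OEt)3, ZnI2, toluene, reflux
Reagents that add atoms: triethyl phosphite, CCOP(OCC)OCC
Why: ZnI2‑mediated Michaelis–Arbuzov‑type phosphonylation of an electron‑rich benzylic alcohol (transesterification to the benzyl phosphite, then zinc‑assisted rearrangement to the phosphonate), with no stereocentre involved.

Step 2
Reactants: 2 diethyl (2,4‑dimethoxybenzyl)phosphonate; 3 3,5‑dihydroxybenzaldehyde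
Product: 4 5‑[(E)‑2‑(2,4‑dimethoxyphenyl)ethenyl]benzene‑1,3‑diol
Conditions: KOtBu (3.3 equiv), THF/DMF, 0 °C→rt; aq. HCl work‑up
Reagents that add atoms: none
Why: Horner–Wadsworth–Emmons olefination, in which the phosphonate anion adds to the aldehyde (its two meta‑phenoxides are not conjugated with the carbonyl and do not shut it down) and syn‑elimination gives the E‑alkene.

Step 3
Reactants: 4 5‑[(E)‑2‑(2,4‑dimethoxyphenyl)ethenyl]benzene‑1,3‑diol (1.5 equiv, excess recovered); 5 3,5‑dimethoxybenzaldehyde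
Product: 6 mono‑sulfone 4‑[(3,5‑dimethoxyphenyl)(4‑methylbenzenesulfonyl)methyl]‑5‑[(E)‑2‑(2,4‑dimethoxyphenyl)ethenyl]benzene‑1,3‑diol (racemic at the sulfonyl carbon)
Conditions: TolSO2Na (1.2 equiv), HCO2H/H2O/MeCN, rt, 48 h
Reagents that add atoms: sodium p‑toluenesulfinate, Cc1ccc(cc1)S(=O)[O-].[Na+]
Why: Three‑component Friedel–Crafts hydroxyalkylation/sulfinate capture (Mannich‑type sulfone synthesis) at one of the two equivalent ring D carbons that are para to one OH and ortho to the other (the site taken in Gattermann, Hoesch and Vilsmeier substitution of orcinol and olivetol), which breaks the mirror symmetry of 4 and installs a latent o‑quinone methide; the sulfonyl‑bearing centre is erased in step 5.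

Step 4
Reactants: 7 4‑methoxybenzyl alcohol; 8 isothiocineole (the enantiomer that gives (2R,3R)‑12 in step 5)
Product: 9 6‑(4‑methoxybenzyl)‑4,7,7‑trimethyl‑6‑thiabicyclo[3.2.1]octan‑6‑ium tetrafluoroborate
Conditions: HBF4·OEt2, CH2Cl2, 0 °C→rt
Reagents that add atoms: tetrafluoroboric acid (diethyl etherate), [H+].F[B-](F)(F)F
Why: SN1‑type S‑alkylation of the sulfide by the 4‑methoxybenzyl cation released from the alcohol by HBF4, with alkylation on the exposed sulfur lone pair giving a single diastereomer at sulfur.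

Step 5
Reactants: 6 mono‑sulfone; 9 4‑methoxybenzyl sulfonium salt
Product: 12 (2R,3R)‑3‑(3,5‑dimethoxyphenyl)‑4‑[(E)‑2‑(2,4‑dimethoxyphenyl)ethenyl]‑2‑(4‑methoxyphenyl)‑2,3‑dihydro‑1‑benzofuran‑6‑ol, via o‑quinone methide 10 (not isolated), via sulfonium ylide 11 (not isolated)
Conditions: Cs2CO3 (4 equiv), CH2Cl2/MeCN, −40 °C→rt; cis isomer removed by chromatography
Reagents that add atoms: none
Why: Proposed new method: base expels sulfinate from the phenoxide of 6 and dearomatises ring D to o‑quinone methide 10, the isothiocineole ylide 11 (one ylide face open) adds through its benzylic carbon to the methide carbon with re‑aromatisation, and the ortho‑phenoxide then displaces the sulfide by 5‑exo‑tet SN2 with inversion to give the trans ring with C7a and C8a both R (the minor cis isomer is removed because it would later epimerise into the enantiomeric trans series); the closest known reactions are the formal [4+1] annulation of in situ o‑quinone methides with carbonyl‑stabilised sulfur ylides to trans‑2,3‑dihydrobenzofurans and the asymmetric epoxidation, aziridination and cyclopropanation with isothiocineole‑derived benzylic ylides.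

Step 6
Reactants: 12 trans‑dihydrobenzofuran stilbene
Product: 14 tetracyclic phenol (7aR,8aR,7bR), via benzylic cation 13 (not isolated)
Conditions: TFA (5 equiv), CH2Cl2, 0 °C→rt
Reagents that add atoms: none
Why: Protonation of the electron‑rich styrene at C8b gives the 2,4‑dimethoxybenzylic cation 13, which is captured by ring B in an intramolecular Friedel–Crafts alkylation (the acid‑mediated ε‑viniferin → ampelopsin B ring closure); C7b is set R by substrate control, ring C going pseudo‑axial to avoid the peri methoxy group of ring B and ending anti to C7a.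

Step 7
Reactants: 14 tetracyclic phenol; 5 3,5‑dimethoxybenzaldehyde
Product: 15 tetracyclic sulfone carrying CH(3,5‑dimethoxyphenyl)(SO2Tol) on ring D between the free OH and C8b (epimer mixture at the sulfonyl carbon)
Conditions: TolSO2Na (1.2 equiv), HCO2H/H2O/MeCN, rt
Reagents that add atoms: sodium p‑toluenesulfinate, Cc1ccc(cc1)S(=O)[O-].[Na+]
Why: The same three‑component Friedel–Crafts hydroxyalkylation/sulfinate capture occurs on the only free phenol ring, at the carbon ortho to the OH and para to the dihydrofuran oxygen (the site formylated in orcinol monomethyl ether), the methyl‑ether rings being less nucleophilic and the weak acid leaving the benzylic ether intact.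

Step 8
Reactants: 1 2,4‑dimethoxybenzyl alcohol; 16 isothiocineole (enantiomer chosen for 7cS,8cS in step 9)
Product: 17 6‑(2,4‑dimethoxybenzyl)‑4,7,7‑trimethyl‑6‑thiabicyclo[3.2.1]octan‑6‑ium tetrafluoroborate
Conditions: HBF4·OEt2, CH2Cl2, −20 °C→0 °C; used at once
Reagents that add atoms: tetrafluoroboric acid (diethyl etherate), [H+].F[B-](F)(F)F
Why: SN1‑type S‑alkylation as in step 4, here with the enantiomeric sulfide and the more easily ionised 2,4‑dimethoxybenzyl alcohol.

Step 9
Reactants: 15 tetracyclic sulfone; 17 2,4‑dimethoxybenzyl sulfonium salt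
Product: 20 nonamethyl ether of the target (7aR,8aR,7bR,7cS,8cS), via o‑quinone methide 18 (not isolated), via sulfonium ylide 19 (not isolated)
Conditions: Cs2CO3 (3 equiv), CH2Cl2/MeCN, −40 °C→rt; diastereomers separated by chromatography
Reagents that add atoms: none
Why: Proposed new method: as in step 5, sulfinate loss dearomatises ring D to o‑quinone methide 18, ylide 19 from the enantiomeric sulfide adds to the methide carbon and the phenoxide closes the ring by SN2 with inversion, so reagent control sets C7c and C8c as trans‑(S,S) independently of the remote core centres (any mismatched product is a separable diastereomer); the closest known reactions are the [4+1] annulation of o‑quinone methides with stabilised sulfur ylides and asymmetric ylide transfer from isothiocineole sulfonium salts.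

Step 10
Reactants: 20 nonamethyl ether
Product: 21 CNP0283541.1 (target)
Conditions: BBr3 (20 equiv), CH2Cl2, −78 °C→rt; then H2O
Reagents that add atoms: none
Why: Exhaustive Lewis‑acid cleavage of the nine aryl methyl ethers (BBr3 demethylation), in which C8a, C8c and C7b cannot epimerise and the two O‑benzylic centres C7a and C7c can at most re‑equilibrate to the trans arrangement already present.

## Compound list

1 | 2,4‑dimethoxybenzyl alcohol | COc1ccc(CO)c(OC)c1 | starting material
2 | diethyl (2,4‑dimethoxybenzyl)phosphonate | CCOP(=O)(Cc1ccc(OC)cc1OC)OCC | intermediate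
3 | 3,5‑dihydroxybenzaldehyde | O=Cc1cc(O)cc(O)c1 | starting material
4 | 5‑[(E)‑2‑(2,4‑dimethoxyphenyl)ethenyl]benzene‑1,3‑diol | COc1ccc(/C=C/c2cc(O)cc(O)c2)c(OC)c1 | intermediate
5 | 3,5‑dimethoxybenzaldehyde | COc1cc(C=O)cc(OC)c1 | starting material
6 | 4‑[(3,5‑dimethoxyphenyl)(4‑methylbenzenesulfonyl)methyl]‑5‑[(E)‑2‑(2,4‑dimethoxyphenyl)ethenyl]benzene‑1,3‑diol, racemic at the sulfonyl carbon | COc1ccc(/C=C/c2cc(O)cc(O)c2C(c2cc(OC)cc(OC)c2)S(=O)(=O)c2ccc(C)cc2)c(OC)c1 | intermediate
7 | 4‑methoxybenzyl alcohol | COc1ccc(CO)cc1 | starting material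
8 | 4,7,7‑trimethyl‑6‑thiabicyclo[3.2.1]octane, isothiocineole (one enantiomer; stereocentres left unspecified in the SMILES of 8, 9, 11, 16, 17 and 19) | CC1CCC2CC1SC2(C)C | starting material
9 | 6‑(4‑methoxybenzyl)‑4,7,7‑trimethyl‑6‑thiabicyclo[3.2.1]octan‑6‑ium tetrafluoroborate (one diastereomer at sulfur, not assigned in the SMILES) | CC1CCC2CC1[S+](Cc1ccc(OC)cc1)C2(C)C.F[B-](F)(F)F | intermediate
10 | o‑quinone methide of 6: 6‑[(3,5‑dimethoxyphenyl)methylidene]‑5‑[(E)‑2‑(2,4‑dimethoxyphenyl)ethenyl]‑3‑hydroxycyclohexa‑2,4‑dien‑1‑one | COc1ccc(/C=C/C2=CC(O)=CC(=O)C2=Cc2cc(OC)cc(OC)c2)c(OC)c1 | intermediate (not isolated)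
11 | 4‑methoxybenzylide of isothiocineole 8 (sulfonium ylide) | CC1CCC2CC1[S+]([CH-]c1ccc(OC)cc1)C2(C)C | intermediate (not isolated)
12 | (2R,3R)‑3‑(3,5‑dimethoxyphenyl)‑4‑[(E)‑2‑(2,4‑dimethoxyphenyl)ethenyl]‑2‑(4‑methoxyphenyl)‑2,3‑dihydro‑1‑benzofuran‑6‑ol | COc1ccc([C@@H]2Oc3cc(O)cc(/C=C/c4ccc(OC)cc4OC)c3[C@H]2c2cc(OC)cc(OC)c2)cc1 | intermediate
13 | 2,4‑dimethoxybenzylic cation from C8b‑protonation of 12 | COc1ccc([C@@H]2Oc3cc(O)cc(C[CH+]c4ccc(OC)cc4OC)c3[C@H]2c2cc(OC)cc(OC)c2)cc1 | intermediate (not isolated)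
14 | tetracyclic phenol (7aR,8aR,7bR): dihydrofuran on ring D, rings D and B bridged by C8a and by C7b–C8b, ring A 4‑methoxyphenyl, ring C 2,4‑dimethoxyphenyl, ring B dimethoxy, one free OH on ring D | COc1ccc([C@@H]2Oc3cc(O)cc4c3[C@H]2c2cc(OC)cc(OC)c2[C@@H](c2ccc(OC)cc2OC)C4)cc1 | intermediate
15 | 14 carrying CH(3,5‑dimethoxyphenyl)(4‑methylbenzenesulfonyl) on ring D between the OH and C8b, epimer mixture at that carbon | COc1ccc([C@@H]2Oc3cc(O)c(C(c4cc(OC)cc(OC)c4)S(=O)(=O)c4ccc(C)cc4)c4c3[C@H]2c2cc(OC)cc(OC)c2[C@@H](c2ccc(OC)cc2OC)C4)cc1 | intermediate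
16 | 4,7,7‑trimethyl‑6‑thiabicyclo[3.2.1]octane, isothiocineole (enantiomer of 8) | CC1CCC2CC1SC2(C)C | starting material
17 | 6‑(2,4‑dimethoxybenzyl)‑4,7,7‑trimethyl‑6‑thiabicyclo[3.2.1]octan‑6‑ium tetrafluoroborate (one diastereomer at sulfur, not assigned in the SMILES) | CC1CCC2CC1[S+](Cc1ccc(OC)cc1OC)C2(C)C.F[B-](F)(F)F | intermediate
18 | o‑quinone methide of 15 (ring D as dienone with exocyclic C8c=C bearing the 3,5‑dimethoxyphenyl group) | COc1ccc([C@@H]2OC3=CC(=O)C(=Cc4cc(OC)cc(OC)c4)C4=C3[C@H]2c2cc(OC)cc(OC)c2[C@@H](c2ccc(OC)cc2OC)C4)cc1 | intermediate (not isolated)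
19 | 2,4‑dimethoxybenzylide of isothiocineole 16 (sulfonium ylide) | CC1CCC2CC1[S+]([CH-]c1ccc(OC)cc1OC)C2(C)C | intermediate (not isolated)
20 | nonamethyl ether of the target (7aR,8aR,7bR,7cS,8cS) | COc1ccc([C@@H]2Oc3cc4c(c5c3[C@H]2c2cc(OC)cc(OC)c2[C@@H](c2ccc(OC)cc2OC)C5)[C@H](c2cc(OC)cc(OC)c2)[C@@H](c2ccc(OC)cc2OC)O4)cc1 | intermediate
21 | CNP0283541.1 (7aR,8aR,7bR,7cS,8cS) | Oc1ccc([C@@H]2Oc3cc4c(c5c3[C@H]2c2cc(O)cc(O)c2[C@@H](c2ccc(O)cc2O)C5)[C@H](c2cc(O)cc(O)c2)[C@@H](c2ccc(O)cc2O)O4)cc1 | target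

## Step count and risks

Total step count: 10. Longest linear sequence: 8 (steps 1, 2, 3, 5, 6, 7, 9, 10).

**Step 3 (one‑sided condensation on the free resorcinol).** It may give the regioisomer between the two OH groups, bis‑adducts or diarylmethane oligomers. The fallback sets out from 4 and comes back at 6, installing the carbon with reversed polarity. Vilsmeier–Haack formylation of 4 (POCl3, DMF, 0 °C, para to OH as with olivetol) gives 2,4‑dihydroxy‑6‑[(E)‑2‑(2,4‑dimethoxyphenyl)ethenyl]benzaldehyde F1. Addition of 3,5‑dimethoxyphenylmagnesium bromide (3.5 equiv, THF) gives 4‑[(3,5‑dimethoxyphenyl)(hydroxy)methyl]‑5‑[(E)‑2‑(2,4‑dimethoxyphenyl)ethenyl]benzene‑1,3‑diol F2. Exchange of the benzylic OH with p‑toluenesulfinic acid (TolSO2Na, HCO2H) returns to 6.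

**Step 5 (new asymmetric [4+1] on a diphenol).** The anionic quinone methide may be too unreactive, or the trans selectivity or ee too low. The fallback sets out from 6 and comes back at 14, replacing ylide control by an enantioselective carbene C–H insertion. Sulfone 6 is hydrolysed through its quinone methide (Cs2CO3, wet MeCN) to the carbinol F2 named above and oxidised in the same flask (MnO2) to {2,4‑dihydroxy‑6‑[(E)‑2‑(2,4‑dimethoxyphenyl)ethenyl]phenyl}(3,5‑dimethoxyphenyl)methanone F3. Both phenols are alkylated (4‑methoxybenzyl chloride, K2CO3, DMF, 60 °C) to the bis(4‑methoxybenzyl) ether F4. Forcing hydrazine condensation (N2H4·H2O, AcOH, EtOH, 100 °C) gives hydrazone F5, and MnO2 oxidation gives the diaryldiazomethane F6. Dirhodium tetrakis[N‑phthaloyl‑(R)‑adamantylglycinate], Rh2(R‑PTAD)4 (or its enantiomer, whichever gives 8aR), inserts the carbene into the ortho O–CH2 bond to give the cis‑(2S,3R)‑dihydrobenzofuran 4‑methoxybenzyl ether F7. TFA with pentamethylbenzene then removes the remaining 4‑methoxybenzyl group, epimerises C7a to trans and closes the seven‑membered ring in one operation, giving 14.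

**Step 9 (second [4+1] at the hindered position with a very electron‑rich, labile sulfonium salt).** The fallback sets out from 15 and comes back at 20, replacing the chiral ylide by a diazo nucleophile and relying on separation of diastereomers. 2,4‑Dimethoxybenzaldehyde and tosylhydrazide give 2,4‑dimethoxybenzaldehyde N‑tosylhydrazone F8. With Cs2CO3 in dioxane at 70 °C this releases (2,4‑dimethoxyphenyl)diazomethane F9 (Bamford–Stevens) while 15 is converted to quinone methide 18. The diazo carbon adds to the methide carbon and the phenoxide displaces N2, giving the two trans dihydrofurans 20 and its (7cR,8cR)‑diastereomer F10, which are separated by chromatography.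

## Further compounds

F1 | step 3 | 2,4‑dihydroxy‑6‑[(E)‑2‑(2,4‑dimethoxyphenyl)ethenyl]benzaldehyde | COc1ccc(/C=C/c2cc(O)cc(O)c2C=O)c(OC)c1
F2 | step 3 | 4‑[(3,5‑dimethoxyphenyl)(hydroxy)methyl]‑5‑[(E)‑2‑(2,4‑dimethoxyphenyl)ethenyl]benzene‑1,3‑diol (racemic) | COc1ccc(/C=C/c2cc(O)cc(O)c2C(O)c2cc(OC)cc(OC)c2)c(OC)c1
F3 | step 5 | {2,4‑dihydroxy‑6‑[(E)‑2‑(2,4‑dimethoxyphenyl)ethenyl]phenyl}(3,5‑dimethoxyphenyl)methanone | COc1ccc(/C=C/c2cc(O)cc(O)c2C(=O)c2cc(OC)cc(OC)c2)c(OC)c1
F4 | step 5 | bis(4‑methoxybenzyl) ether of F3 | COc1ccc(/C=C/c2cc(OCc3ccc(OC)cc3)cc(OCc3ccc(OC)cc3)c2C(=O)c2cc(OC)cc(OC)c2)c(OC)c1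
F5 | step 5 | hydrazone of F4 | COc1ccc(/C=C/c2cc(OCc3ccc(OC)cc3)cc(OCc3ccc(OC)cc3)c2C(=NN)c2cc(OC)cc(OC)c2)c(OC)c1
F6 | step 5 | diaryldiazomethane from F5 | COc1ccc(/C=C/c2cc(OCc3ccc(OC)cc3)cc(OCc3ccc(OC)cc3)c2C(=[N+]=[N-])c2cc(OC)cc(OC)c2)c(OC)c1
F7 | step 5 | (2S,3R)‑cis‑3‑(3,5‑dimethoxyphenyl)‑4‑[(E)‑2‑(2,4‑dimethoxyphenyl)ethenyl]‑6‑(4‑methoxybenzyloxy)‑2‑(4‑methoxyphenyl)‑2,3‑dihydro‑1‑benzofuran | COc1ccc([C@H]2Oc3cc(OCc5ccc(OC)cc5)cc(/C=C/c4ccc(OC)cc4OC)c3[C@H]2c2cc(OC)cc(OC)c2)cc1
F8 | step 9 | 2,4‑dimethoxybenzaldehyde N‑tosylhydrazone | COc1ccc(/C=N/NS(=O)(=O)c2ccc(C)cc2)c(OC)c1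
F9 | step 9 | (2,4‑dimethoxyphenyl)diazomethane | COc1ccc(C=[N+]=[N-])c(OC)c1
F10 | step 9 | (7aR,8aR,7bR,7cR,8cR)‑diastereomer of 20 | COc1ccc([C@@H]2Oc3cc4c(c5c3[C@H]2c2cc(OC)cc(OC)c2[C@@H](c2ccc(OC)cc2OC)C5)[C@@H](c2cc(OC)cc(OC)c2)[C@H](c2ccc(OC)cc2OC)O4)cc1
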